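The data are simulated for substances that don't exist; scatter was added.

The substrate balance is the invariant to watch: in this closed flask every fraction of the substrate charged stands somewhere, and target gets what other routes leave. Substrate, at 0.53 M against 1.33 M of partner A and 1.33 M of partner B in the flasks asked about, is charged in a smaller amount than either partner and we take it as the limiting reagent, so we count in fractions of its charge.

| flask | substrate | partner A | partner B | temperature | remark | time |
|---|---|---|---|---|---|---|
| Saturday's | 0.53 M | 1.33 M | 0.67 M | 35 °C | run made earlier |  |
| Wednesday's | 0.53 M | 1.33 M | 2.7 M | 60 °C | run made earlier |  |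
| delta | 0.53 M | 1.33 M | 1.33 M | 80 °C |  | 2.0 min |
| gamma | 0.53 M | 1.33 M | 1.33 M | 40 °C |  | 2.0 min |
| epsilon | 0.53 M | 1.33 M | 1.33 M | 60 °C |  | 2.0 min |

| run | time / min | target / % |
|---|---|---|
| Saturday's | 2.50 | 0.1 |
| Saturday's | 6.00 | 0.5 |
| Saturday's | 12.0 | 1.9 |
| Saturday's | 20.0 | 2.9 |
| Wednesday's | 0.667 | 2.0 |
| Wednesday's | 2.00 | 17.0 |
| Wednesday's | 4.00 | 35.5 |
| Wednesday's | 5.00 | 41.4 |

(standard deviation of a reading: 0.3 percentage points)

1. the flask with the highest amount of target, in percent of the substrate charged ("all alike" if they lie within 1.5 percentage points) (delta / gamma / epsilon / all alike)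
2. final target, as a percentage of the substrate charged, in delta
3. final target, as a percentage of the substrate charged, in gamma
4. final target, as a percentage of the substrate charged, in epsilon



We read Wednesday's run down its column. Between the second and third rows target grows at 0.0925 min⁻¹ of the charge, with target near 26.2 %. Between the third and fourth rows it grows at 0.0590 min⁻¹, with target near 38.4 %. If the slope is proportional to the room left under a fixed top, these two rows give that top. We call it the ceiling, the fraction of the substrate charge that can become target, and in Wednesday's run it reads 59.9 %. This is a rough reading, since the last slope rests on two readings with a scatter of 0.3 percentage points each. The same rows give a rate constant of 0.275 min⁻¹, and the first two rows give a lag of 0.489 min. Saturday's last row, 2.9 %, lies too low to show a bend.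

For delta we take the constant as first order in partner B and multiply it by 4 for the hotter bath, a doubling per 10 degrees. That gives 0.541 min⁻¹, and under Wednesday's ceiling, carried over unchanged as our assumption, with the lag kept, 33.5 % at 2.0 min. For gamma and epsilon we accept the forecast, whose values lie below the ceiling.

The forecast names delta: delta 52 % (30 % to 70 %), “unless side reactions appear”; gamma 0.4 % (0.1 % to 1.2 %); epsilon 8 % (5 % to 13 %). Our delta is lower than the forecast's.

The flasks give delta as the highest: delta 27.5 %, gamma 0.308 %, epsilon 6.29 %.

    2 open intermediate → homo product (k = 0.00102 M⁻¹ s⁻¹, Ea = 59.0 kJ mol⁻¹)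
    open intermediate + second intermediate → target (k = 0.00773 M⁻¹ s⁻¹, Ea = 60.0 kJ mol⁻¹)
    partner B + partner A → second intermediate (k = 0.00576 M⁻¹ s⁻¹, Ea = 71.0 kJ mol⁻¹)
    substrate + second intermediate → side product (k = 0.0407 M⁻¹ s⁻¹, Ea = 58.0 kJ mol⁻¹)
    substrate + partner B → open intermediate (k = 0.00786 M⁻¹ s⁻¹, Ea = 61.0 kJ mol⁻¹)
    (constants at 60 °C)

Delta at 2.00 min holds 58.0 % as side product and 2.43 % as homo product, so its ceiling at that moment stands at 39.5 %, lower than Wednesday's reading. Target fills 27.5 % of that, and open intermediate holds 12.0 % beside 0.0503 % of substrate; at 20.0 min target stands at 39.3 %. The same balance on epsilon's neighbour at 85 °C, at 2.00 min, takes off 58.8 % of side product and 2.42 % of homo product, which leaves a ceiling of 38.8 %. Target there is 32.2 %, and open intermediate holds 6.66 %.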